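**Retrosynthetic overview** (ring atoms of the target: O1, O2, C3 (CH2CO2Me), C4 (Et), C5, C6 (Et, alkenyl))
1. Last bond: C3–O2, by intramolecular peroxy-Michael addition of a C6 hydroperoxide onto an (E)-enoate that comes from Wittig opening of a 1,2-dioxan-3-ol.
2. Key C–O bond: C6–O1, formed when a γ-lactol is ring-expanded with H2O2 under a chiral Brønsted acid; a tethered perhydrate captures the tertiary allyl cation at C6 and sets C6.
3. Lactol ⇐ γ-lactone ⇐ alkenyllithium + ethyl (R)-2-ethyl-4-oxohexanoate (C4 by copper-catalysed conjugate addition of Et2Zn).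
4. Alkenyl iodide ⇐ ethylcupration/iodination of (S)-4-ethyloct-1-yne ⇐ acetylide + (S)-2-ethylhexyl iodide ⇐ zirconium-catalysed ethylalumination of hex-1-ene.
5. Ring order: oxolane first (lactone, lactol), then expansion to the 1,2-dioxane, which is opened and reclosed once in the final step.

Assumption: the sense of induction of the chiral catalyst in step 1 is taken by analogy and that of step 8 must be found by experiment; both antipodes of each, and of the step 5 ligand, are available and the one that gives the stated product is used.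

**Step 1**
Reactants: 1 hex-1-ene; 2 triethylaluminium; 3 iodine
Product: 5 (S)-3-(iodomethyl)heptane, via alkylalane 4 (not isolated)
Conditions: Et3Al (1.1 equiv), (+)-bis(1-neomenthylindenyl)zirconium dichloride (5 mol%), CH2Cl2, 0 °C to rt; then I2 (3 equiv), THF, 0 °C
Reagents that add atoms: triethylaluminium, CC[Al](CC)CC; iodine, II
Why: Negishi zirconium-catalysed asymmetric carboalumination (ZACA) adds Et–Al across the terminal alkene with ethyl on C2 (about 90–93% ee is typical for ethylalumination), and iodinolysis of the C–Al bond leaves the new stereocentre untouched.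

**Step 2**
Reactants: 5 (S)-3-(iodomethyl)heptane; 6 lithium acetylide–ethylenediamine complex
Product: 7 (S)-4-ethyloct-1-yne
Conditions: LiC≡CH·H2NCH2CH2NH2 (1.5 equiv), DMSO, rt
Reagents that add atoms: lithium acetylide–ethylenediamine complex, [Li]C#C.NCCN
Why: SN2 alkylation of acetylide by the primary iodide; the stereocentre is β to the reacting carbon and is not affected.

**Step 3**
Reactants: 7 (S)-4-ethyloct-1-yne; 8 ethylmagnesium bromide; 3 iodine
Product: 10 (1E,4S)-2,4-diethyl-1-iodooct-1-ene, via alkenylcopper 9 (not isolated)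
Conditions: EtMgBr (1.1 equiv), CuBr·SMe2 (1.1 equiv), Et2O/Me2S, −45 °C; 7, −45 to −25 °C; then I2, THF, −78 to 0 °C
Reagents that add atoms: ethylmagnesium bromide, CC[Mg]Br; iodine, II
Why: Normant carbocupration adds ethylcopper syn across the terminal alkyne with ethyl on the internal carbon, and iodinolysis with retention gives the trisubstituted alkenyl iodide with iodine cis to the new ethyl group (E).

**Step 4**
Reactants: 11 diethyl (2-oxobutyl)phosphonate; 12 ethyl glyoxylate
Product: 13 ethyl (E)-4-oxohex-2-enoate
Conditions: K2CO3, THF/H2O, 0 °C to rt (12 used as its commercial toluene solution)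
Reagents that add atoms: ethyl glyoxylate, CCOC(=O)C=O
Why: Horner–Wadsworth–Emmons olefination with a stabilised β-ketophosphonate gives the E ene-dicarbonyl compound.

**Step 5**
Reactants: 13 ethyl (E)-4-oxohex-2-enoate; 14 diethylzinc
Product: 16 ethyl (R)-2-ethyl-4-oxohexanoate, via zinc enolate 15 (not isolated)
Conditions: Et2Zn (1.5 equiv), Cu(OTf)2 (2 mol%), O,O′-(1,1′-binaphthyl-2,2′-diyl) N,N-bis(1-phenylethyl)phosphoramidite (4 mol%, Feringa's matched diastereomer, enantiomer as required for (R)-16), toluene, −30 °C; aq NH4Cl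
Reagents that add atoms: diethylzinc, CC[Zn]CC
Why: Copper-catalysed asymmetric conjugate addition (Feringa type); Et2Zn with copper–phosphoramidite adds to enones but not to simple enoates, so ethyl goes β to the ketone (α to the ester) and the ligand sets C4 as R.

**Step 6**
Reactants: 10 (1E,4S)-2,4-diethyl-1-iodooct-1-ene; 16 ethyl (R)-2-ethyl-4-oxohexanoate
Product: 19 (3R,5RS)-3,5-diethyl-5-[(1E,4S)-2,4-diethyloct-1-en-1-yl]oxolan-2-one, via alkenyllithium 17 (not isolated), via lithium alkoxide 18 (not isolated)
Conditions: 10 (1.2 equiv), t-BuLi (2.4 equiv), Et2O, −78 °C; then 16, −78 to −20 °C; aq NH4Cl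
Reagents that add atoms: none
Why: Iodine–lithium exchange with retention of alkene geometry, 1,2-addition of the alkenyllithium to the ketone (much faster than to the ester at −78 °C) and lactonisation of the tertiary alkoxide; the new carbinol centre forms as both epimers, which is harmless because step 8 erases and resets it.

**Step 7**
Reactants: 19 (3R,5RS)-3,5-diethyl-5-[(1E,4S)-2,4-diethyloct-1-en-1-yl]oxolan-2-one
Product: 20 (2RS,3R,5RS)-3,5-diethyl-5-[(1E,4S)-2,4-diethyloct-1-en-1-yl]oxolan-2-ol
Conditions: i-Bu2AlH (1.1 equiv), CH2Cl2, −78 °C; aq potassium sodium tartrate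
Reagents that add atoms: none
Why: Partial reduction of a γ-lactone to the lactol with i-Bu2AlH at low temperature; no acid is used, so the acid-labile tertiary allylic C–O bond and the alkene geometry stay intact.

**Step 8**
Reactants: 20 (2RS,3R,5RS)-3,5-diethyl-5-[(1E,4S)-2,4-diethyloct-1-en-1-yl]oxolan-2-ol; 21 hydrogen peroxide
Product: 23 (3RS,4R,6S)-4,6-diethyl-6-[(1E,4S)-2,4-diethyloct-1-en-1-yl]-1,2-dioxan-3-ol, via 2-hydroperoxyoxolane 22 (not isolated)
Conditions: H2O2 (1.2 equiv, anhydrous ethereal solution), (R)-3,3′-bis(2,4,6-triisopropylphenyl)-1,1′-binaphthyl-2,2′-diyl N-(trifluoromethylsulfonyl)phosphoramide (5 mol%), MgSO4, toluene, −40 °C; Et3N quench at −40 °C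
Reagents that add atoms: hydrogen peroxide, OO
Why: Proposed new method: stereoconvergent perhydrolytic ring expansion of a γ-lactol to a 1,2-dioxan-3-ol – acid-catalysed acetal exchange first gives the 2-hydroperoxyoxolane 22, the chiral phosphoramide then ionises its tertiary, doubly allylic C–O bond to a contact ion pair of the 1,1,3,3-tetraalkylallyl cation and the chiral anion while the C3 perhydrate [CH(OH)OOH] stays on the tether, and 6-exo capture by the terminal peroxy oxygen forms the C6–O1 bond of the 1,2-dioxane (the tether allows attack only at C6 and not at the equally substituted alkene terminus; rotation about the allyl C–C bonds is slow at −40 °C so the E alkene should survive; C5–C6 rotation is faster than ion-pair collapse, so both lactol epimers give one common ion pair and the hydrogen-bonded phosphoramide anion selects the face, setting 6S; return to the oxolane is reversible and non-productive, while exchanging hydroperoxide plus ether for dialkyl peroxide plus hydroxyl and a five- for a six-membered ring makes the expansion downhill and the product slower to re-ionise); closest known reaction types are chiral N-triflylphosphoramide-catalysed intramolecular allylic substitution through allyl cation/phosphoramide contact ion pairs (phenol oxygen nucleophiles giving 2H-chromenes), acid-mediated perhydrolysis of acetals and tertiary alcohols, and stereospecific intramolecular alkylation of hydroperoxides by oxetanes.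

**Step 9**
Reactants: 23 (3RS,4R,6S)-4,6-diethyl-6-[(1E,4S)-2,4-diethyloct-1-en-1-yl]-1,2-dioxan-3-ol; 24 methyl (triphenylphosphoranylidene)acetate
Product: 27 methyl 2-[(3S,4R,6S)-4,6-diethyl-6-[(1E,4S)-2,4-diethyloct-1-en-1-yl]-1,2-dioxan-3-yl]acetate, via hydroperoxy aldehyde 25 (not isolated), via hydroperoxy enoate 26 (not isolated)
Conditions: Ph3P=CHCO2Me (1.2 equiv), CH2Cl2, 0 °C to rt; then Et2NH (0.3 equiv), CF3CH2OH, rt
Reagents that add atoms: methyl (triphenylphosphoranylidene)acetate, COC(=O)C=P(c1ccccc1)(c1ccccc1)c1ccccc1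
Why: Wittig olefination of the ring-opened hydroperoxy aldehyde tautomer with a neutral stabilised ylide (no epimerisation at C4) followed by amine-mediated 6-exo intramolecular peroxy-Michael (oxa-Michael) addition through a chair in which the C4 ethyl, the C6 ethyl and the enoate are all equatorial, which gives the 3,4-trans product (3S) while the C6–O bond is never broken.

**Compound list**
1 | hex-1-ene | C=CCCCC | starting material
2 | triethylaluminium | CC[Al](CC)CC | starting material
3 | iodine | II | starting material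
4 | diethyl[(2S)-2-ethylhexyl]aluminium | CCCC[C@H](CC)C[Al](CC)CC | intermediate
5 | (S)-3-(iodomethyl)heptane | CCCC[C@H](CC)CI | intermediate
6 | lithium acetylide–ethylenediamine complex | [Li]C#C.NCCN | starting material
7 | (S)-4-ethyloct-1-yne | CCCC[C@H](CC)CC#C | intermediate
8 | ethylmagnesium bromide | CC[Mg]Br | starting material
9 | [(1E,4S)-2,4-diethyloct-1-en-1-yl]copper (MgBr2 complex) | CCCC[C@H](CC)C/C(=C/[Cu])CC | intermediate
10 | (1E,4S)-2,4-diethyl-1-iodooct-1-ene | CCCC[C@H](CC)C/C(=C/I)CC | intermediate
11 | diethyl (2-oxobutyl)phosphonate | CCC(=O)CP(=O)(OCC)OCC | starting material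
12 | ethyl glyoxylate | CCOC(=O)C=O | starting material
13 | ethyl (E)-4-oxohex-2-enoate | CCC(=O)/C=C/C(=O)OCC | intermediate
14 | diethylzinc | CC[Zn]CC | starting material
15 | ethylzinc enolate of ethyl (R)-2-ethyl-4-oxohexanoate | CC[Zn]OC(CC)=C[C@@H](CC)C(=O)OCC | intermediate
16 | ethyl (R)-2-ethyl-4-oxohexanoate | CCC(=O)C[C@@H](CC)C(=O)OCC | intermediate
17 | [(1E,4S)-2,4-diethyloct-1-en-1-yl]lithium | CCCC[C@H](CC)C/C(=C/[Li])CC | intermediate
18 | lithium alkoxide of ethyl (2R,4RS,5E,8S)-2,4,6,8-tetraethyl-4-hydroxydodec-5-enoate | CCCC[C@H](CC)C/C(=C/C(O[Li])(CC)C[C@@H](CC)C(=O)OCC)CC | intermediate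
19 | (3R,5RS)-3,5-diethyl-5-[(1E,4S)-2,4-diethyloct-1-en-1-yl]oxolan-2-one | CCCC[C@H](CC)C/C(=C/C1(CC)C[C@@H](CC)C(=O)O1)CC | intermediate
20 | (2RS,3R,5RS)-3,5-diethyl-5-[(1E,4S)-2,4-diethyloct-1-en-1-yl]oxolan-2-ol | CCCC[C@H](CC)C/C(=C/C1(CC)C[C@@H](CC)C(O)O1)CC | intermediate
21 | hydrogen peroxide | OO | starting material
22 | (2RS,3R,5RS)-3,5-diethyl-5-[(1E,4S)-2,4-diethyloct-1-en-1-yl]-2-hydroperoxyoxolane | CCCC[C@H](CC)C/C(=C/C1(CC)C[C@@H](CC)C(OO)O1)CC | intermediate
23 | (3RS,4R,6S)-4,6-diethyl-6-[(1E,4S)-2,4-diethyloct-1-en-1-yl]-1,2-dioxan-3-ol | CCCC[C@H](CC)C/C(=C/[C@]1(CC)C[C@@H](CC)C(O)OO1)CC | intermediate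
24 | methyl (triphenylphosphoranylidene)acetate | COC(=O)C=P(c1ccccc1)(c1ccccc1)c1ccccc1 | starting material
25 | (2R,4S,5E,8S)-2,4,6,8-tetraethyl-4-hydroperoxydodec-5-enal | CCCC[C@H](CC)C/C(=C/[C@@](CC)(OO)C[C@@H](CC)C=O)CC | intermediate
26 | methyl (2E,4R,6S,7E,10S)-4,6,8,10-tetraethyl-6-hydroperoxytetradeca-2,7-dienoate | CCCC[C@H](CC)C/C(=C/[C@@](CC)(OO)C[C@@H](CC)/C=C/C(=O)OC)CC | intermediate
27 | methyl 2-[(3S,4R,6S)-4,6-diethyl-6-[(1E,4S)-2,4-diethyloct-1-en-1-yl]-1,2-dioxan-3-yl]acetate | CCCC[C@H](CC)C/C(=C/[C@]1(CC)C[C@@H](CC)[C@H](CC(=O)OC)OO1)CC | target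

**Totals and risks**
Total step count: 9. Longest linear sequence: 7 steps (steps 1, 2, 3, 6, 7, 8, 9).

The three steps most likely to fail:

Step 8 (the proposed new step). Possible failures are proton loss from the allyl cation to trienes, capture of the cation by free H2O2 or water at the far allyl terminus (which would erode the E geometry), weak facial control by the anion, and slow equilibration at C6 if the product is left with the acid. The reaction must therefore be stopped as soon as 22 is consumed. The fallback uses known chemistry, sets out from lactol 20 and comes back to the route at 26. Wittig reaction of 20 with 24 (CH2Cl2, rt, kept neutral) gives methyl (2E,4R,6RS,7E,10S)-4,6,8,10-tetraethyl-6-hydroxytetradeca-2,7-dienoate F1. Classical SN1 perhydrolysis of the tertiary alcohol (ethereal H2O2, cat. H2SO4, −20 °C) gives 26 together with its C6 epimer, methyl (2E,4R,6R,7E,10S)-4,6,8,10-tetraethyl-6-hydroperoxytetradeca-2,7-dienoate F2. The mixture is cyclised as in the second half of step 9 to 27 and the epimeric methyl 2-[(4R,6R)-4,6-diethyl-6-[(1E,4S)-2,4-diethyloct-1-en-1-yl]-1,2-dioxan-3-yl]acetate F3, which is removed by HPLC. In this fallback C6 is not controlled (about 1:1) and the material throughput is halved.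

Step 9. Possible failures are oxidation of the ylide by the free hydroperoxide, a slow Wittig reaction on the cyclic peroxy-hemiacetal, and a low 3,4-trans to cis ratio in the peroxy-Michael closure.

Step 5. The enantioselectivity and the regiochemistry (β to ketone against β to ester) are unproven for this ene-keto ester, and any loss of ee at C4 ends up as a diastereomer of 27. The fallback sets out from phosphonate 11 and comes back at 16. Horner–Wadsworth–Emmons reaction of 11 with ethyl 2-oxobutanoate (K2CO3, THF/H2O) gives ethyl (E)-2-ethyl-4-oxohex-2-enoate F4. Asymmetric transfer hydrogenation by iminium catalysis (Hantzsch ester, valine tert-butyl ester salt of 3,3′-bis(2,4,6-triisopropylphenyl)-1,1′-binaphthyl-2,2′-diyl hydrogen phosphate with the catalyst enantiomer chosen to give (R)-16, Bu2O, 60 °C) delivers hydride to the carbon β to the ketone and sets C4 by reduction instead of by C–C bond formation.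

**Further compounds**
F1 | step 8 | methyl (2E,4R,6RS,7E,10S)-4,6,8,10-tetraethyl-6-hydroxytetradeca-2,7-dienoate | CCCC[C@H](CC)C/C(=C/C(O)(CC)C[C@@H](CC)/C=C/C(=O)OC)CC
F2 | step 8 | methyl (2E,4R,6R,7E,10S)-4,6,8,10-tetraethyl-6-hydroperoxytetradeca-2,7-dienoate | CCCC[C@H](CC)C/C(=C/[C@](CC)(OO)C[C@@H](CC)/C=C/C(=O)OC)CC
F3 | step 8 | methyl 2-[(3RS,4R,6R)-4,6-diethyl-6-[(1E,4S)-2,4-diethyloct-1-en-1-yl]-1,2-dioxan-3-yl]acetate | CCCC[C@H](CC)C/C(=C/[C@@]1(CC)C[C@@H](CC)C(CC(=O)OC)OO1)CC
F4 | step 5 | ethyl (E)-2-ethyl-4-oxohex-2-enoate | CCC(=O)/C=C(\CC)C(=O)OCC
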